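## The problem

Prostaglandin F1α (34) is a cyclopentane (C8–C12 in prostanoid numbering, C1 = carboxyl carbon) with four contiguous stereocentres. These are the saturated C1–C7 acid chain on C8, hydroxyls on C9 and C11, and the C13–C20 chain on C12. A fifth, isolated carbinol centre lies at C15 beyond an E C13=C14 alkene. The two chains are trans, and both ring hydroxyls lie on the face of the C8 chain (8R,9S,11R,12R), so a single face-selective addition to a flat ring cannot set all four centres.

The ring centres can be relayed. C11 and C12 can be fixed in an open chain, C12 can steer the creation of C8 during ring closure, and the C8 substituent can steer a hydride onto a C9 ketone. C15 is out of reach of the ring and needs reagent control.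

The fragile stages are these. A C9 ketone with oxygen on C11 (and, for a time, on C7) is a β-oxygenated ketone open to elimination and retro-aldol cleavage. Aldehydes at C8 or C13 carry an epimerisable α-centre (C12) and a β-silyloxy leaving group. The allylic C15 alcohol does not tolerate strong acid.

The enabling feature is that C9 is a carbinol next to C8 while C7 is a plain CH2 in a chain without any alkene. A C9 nitrile oxide can therefore add across a C7=C8 alkene and form the C8–C9 ring bond. The resulting isoxazoline is a latent C9 ketone whose N–O bond and C7 oxygen are absent from the target and can be removed.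

## Retrosynthesis

**Unmasking (34 ⇐ 33 ⇐ 32).** No skeletal bond is cut. The acid is carried as its methyl ester 33 and the ring hydroxyls as silyl ethers in 32, so that only ester hydrolysis and fluoride cleavage remain once all stereocentres are in place.

**C13=C14 and C15 (32 ⇐ 31 ⇐ 28 + 29).** The C13=C14 bond is cut by a Horner–Wadsworth–Emmons disconnection to aldehyde 28 and phosphonate 29, and the C15–H bond by a CBS reduction of enone 31. Adding a preformed chiral ω chain as a nucleophile would need a ring enone, which this plan never passes through. The olefination gives the E geometry by itself and leaves C15 to a catalyst. Aldehyde 28 already holds all four ring centres and the complete acid chain. The forward steps must not epimerise C12.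

**Redox and protecting-group relay (28 ⇐ 27 ⇐ 26 ⇐ 25 ⇐ 24).** No C–C bond is cut. The C13 aldehyde comes from a benzyl ether and the 9α-alcohol from ketone 24 by a bulky hydride. O9 is silylated in 26 so that debenzylation, oxidation and olefination meet only one free function at a time. The forward demand is β-face hydride delivery at C9, which the C8 chain and the C11 silyl ether on the α face should enforce.

**Removing the tether atoms (24 ⇐ 23 ⇐ 22 ⇐ 20).** Hydrogenolysis of the N–O bond of isoxazoline 20 and hydrolysis of the imine give β-hydroxy ketone 22. Barton–McCombie deoxygenation through thionocarbonate 23 removes the oxygen on C7. This order is preferred to dehydration and conjugate reduction because it keeps the C8 centre that the cycloaddition sets. It asks for acylation of a β-hydroxy ketone without elimination.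

**Key disconnection (20 ⇐ 19 ⇐ 18).** The C8–C9 and C7–O bonds are cut together, opening both rings to the acyclic oxime 18 via nitrile oxide 19. Cuts at C8–C12 or C9–C10 would need a separate tactic for each stereocentre. Here C12 controls C8 through the geometry of the tether, and the carbocycle forms with the C9 oxidation level already right. One correction is made to the usual description of such adducts: C9 is trigonal in 20, so the fusion bond carries one stereocentre (C8), and the second centre formed is C7. Oxime 18 has only two stereocentres and no ring. The forward reaction must be face-selective at C8 and must find only one alkene.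

**C7=C8 (18 ⇐ 17 ⇐ 16 ⇐ 15 ⇐ 11 + 13; 13 ⇐ 12).** The alkene is cut by a Wittig disconnection to aldehyde 11 and phosphonium salt 13, which is made from bromo ester 12 and brings in C1–C7 complete and saturated. The Z geometry is required because it is the source of the allylic 1,3-strain that directs the cycloaddition. The C9 terminus is then adjusted from silyl ether to alcohol, aldehyde and oxime. The forward demand is Z selectivity without loss of the C12 centre.

**C11–C12 (11 ⇐ 10 ⇐ 9 ⇐ 8 ⇐ 4 + 5; 4 ⇐ 1 + 2).** The C11–C12 bond is cut by an Evans syn aldol between imide 4 and aldehyde 5. This is preferred to a C12–C13 or C12–C8 alkylation of a preformed C11 carbinol because both centres arise at once from achiral pieces under control of auxiliary 2. C13 enters as a benzyloxymethyl group from acid 1 and stays saturated until after the cycloaddition. The trans C11/C12 ring relationship corresponds to the syn aldol. The forward demand is clean enolisation of a β-benzyloxy imide.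

## Roads not taken

**Alternative 1:** The C11–O bond and the C13=C14 π bond are traced back to a cyclopropane (C11–C12–C13) with an ionisable oxygen on C14. In the forward key step the bicyclo[3.1.0]hexane orthoformate A2 is subjected to formolysis. C14 ionises, the C11–C13 bond opens in a cyclopropylcarbinyl-to-homoallyl shift, and formate enters at C11 from the α face with inversion, giving the bisformate lactone A1.

- Merits: one step creates the E alkene and the 11α oxygen stereospecifically from a rigid scaffold. The whole ω chain, O15 included, is already present. No tin chemistry is needed.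
- Weak points: C15 must be set before the step, by a dihydroxylation outside the influence of the ring, so it needs separation or separate reagent control. The cation can also collapse at C14 or by other cyclopropylcarbinyl pathways. A1 holds only C6 and C7 of the acid chain. The usual lactol olefination then brings in a C5=C6 alkene, which for 34 must be hydrogenated in the presence of C13=C14.
- Comparison: Alternative 1 is ahead in what the key step achieves and in ω-chain convergence. The chosen plan sets against this a C1–C7 chain that arrives saturated in step 7, C15 set by a catalyst in step 20, and no late alkene-versus-alkene hydrogenation. It pays with more redox and protecting-group steps at C7, C9 and C13.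

**Alternative 2:** The C8–C12 bond is cut by a retro ring contraction. The cyclohexane amino alcohol A4 would be elaborated from phloroglucinol A5 by ring hydrogenation and stepwise differentiation of the three oxygens. In the forward key step A4 is diazotised in aqueous acid. The equatorial diazonium group on C12 leaves while the antiperiplanar C8–C13 bond migrates, with inversion at C12 and retention at C8, so the ring contracts and the C13 carbinol becomes the aldehyde of A3.

- Merits: a cheap flat precursor whose all-cis oxygen pattern maps onto O9, O11 and O13. The semipinacol shift is stereospecific and gives the C13 aldehyde directly, trans to C8.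
- Weak points: the cyclohexane precursor is achiral, so a single enantiomer needs resolution or desymmetrisation. Many steps are spent telling three like oxygens apart and placing nitrogen. Diazonium ions partition between migration, elimination, hydride shift and capture by water. As in Alternative 1, only C6 and C7 are present, so the C5=C6 hydrogenation problem returns.
- Comparison: at the C13 aldehyde stage this road and the chosen plan are equal, since both continue by olefination and C15 reduction, and Alternative 2 is better in raw-material cost. The chosen plan offers absolute configuration from an auxiliary in step 2 and a complete acid chain.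

**Alternative 3:** Both aldol bonds, C8–C9 and C11–C12, are cut, reducing the core to two molecules of succinaldehyde A7. In the forward key step an enamine-catalysed intermolecular aldol under a chiral secondary amino acid forms C8–C9 and sets C8 and C9. O9 closes a lactol onto C6, and a secondary ammonium salt then drives the intramolecular aldol condensation that forms C11–C12 and the enal A6.

- Merits: the bicyclic core arises in one operation from a four-carbon dialdehyde, with catalytic enantiocontrol and no protecting groups. The enal invites conjugate addition of an ω-chain organocopper reagent at C12 with C15 preset. The formyl carbon on C11 can be excised to reveal O11, and the lactol is ready for chain extension.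
- Weak points for 34: A7 oligomerises under the conditions that dimerise it, so the throughput of the key step is inherently limited. The ω chain needs a separately prepared enantiopure vinyl metal. The lactol olefination again delivers a C5=C6 alkene that must be hydrogenated selectively beside C13=C14.
- Comparison: in step count Alternative 3 is clearly better and the chosen plan cannot match it. What the chosen plan has to set against this is a saturated acid chain without any chemoselective hydrogenation, stereocentres that arise in separate and individually correctable steps, and no dependence on a polymerisation-prone dialdehyde.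

Key step: step 11

Remark on the chemistry: oxime 18 is taken as the E/Z mixture that forms, since both isomers give the same nitrile oxide 19. Prostanoid locants (C1–C20) are used for all intermediates.

## Route

Step 1
Reactants: 1 3-(benzyloxy)propanoic acid; 2 (S)-4-benzyl-1,3-oxazolidin-2-one
Product: 4 (S)-4-benzyl-3-[3-(benzyloxy)propanoyl]-1,3-oxazolidin-2-one, via mixed pivalic anhydride 3 (not isolated)
Conditions: t-BuCOCl, Et3N, THF, −20 °C; then 2, LiCl, −20 °C → rt
Reagents that add atoms: none
Why: Mixed-anhydride N-acylation of the oxazolidinone promoted by LiCl; no strong base is used, so the β-benzyloxy acid is not exposed to elimination.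

Step 2
Reactants: 4 N-acyl oxazolidinone; 5 3-[(tert-butyldimethylsilyl)oxy]propanal
Product: 8 (S)-4-benzyl-3-[(2S,3R)-2-[(benzyloxy)methyl]-5-[(tert-butyldimethylsilyl)oxy]-3-hydroxypentanoyl]-1,3-oxazolidin-2-one, via Z boron enolate 6 (not isolated), via boron aldolate 7 (not isolated)
Conditions: Bu2BOTf, Et3N, CH2Cl2, 0 °C; then 5, −78 → 0 °C; then pH 7 buffer, MeOH, 30% H2O2, 0 °C
Reagents that add atoms: none
Why: Evans syn aldol: the Z dibutylboron enolate reacts through a closed chair transition state on the enolate face away from the benzyl group of the auxiliary, setting C12 (S) and C11 (R) in the syn relationship that becomes trans on the ring. The covalent boron enolate, kept at or below 0 °C, should not expel benzyloxide.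

Step 3
Reactants: 8 syn aldol adduct
Product: 9 (S)-4-benzyl-3-[(2S,3R)-2-[(benzyloxy)methyl]-5-[(tert-butyldimethylsilyl)oxy]-3-[(triisopropylsilyl)oxy]pentanoyl]-1,3-oxazolidin-2-one
Conditions: i-Pr3SiOTf, 2,6-lutidine, CH2Cl2, 0 °C → rt
Reagents that add atoms: triisopropylsilyl trifluoromethanesulfonate, CC(C)[Si](C(C)C)(C(C)C)OS(=O)(=O)C(F)(F)F
Why: Silyl triflate silylation of a hindered secondary alcohol; the triisopropylsilyl ether on O11 is chosen to outlast the later removal of the primary tert-butyldimethylsilyl ether and to shield the α face.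

Step 4
Reactants: 9 silylated imide
Product: 10 (2S,3R)-2-[(benzyloxy)methyl]-5-[(tert-butyldimethylsilyl)oxy]-3-[(triisopropylsilyl)oxy]pentan-1-ol
Conditions: LiBH4, MeOH (1 equiv), THF, 0 °C
Reagents that add atoms: none
Why: Reductive removal of the auxiliary by hydride attack at the exocyclic imide carbonyl; silyl and benzyl ethers are inert and auxiliary 2 is released for recovery.

Step 5
Reactants: 10 primary alcohol
Product: 11 (2S,3R)-2-[(benzyloxy)methyl]-5-[(tert-butyldimethylsilyl)oxy]-3-[(triisopropylsilyl)oxy]pentanal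
Conditions: Dess–Martin periodinane, pyridine, CH2Cl2, 0 °C → rt
Reagents that add atoms: none
Why: Dess–Martin oxidation under buffered, non-basic conditions gives the α-branched aldehyde (C8) without epimerising C12 or eliminating the C11 silyloxy group; the aldehyde is used at once.

Step 6
Reactants: 12 methyl 7-bromoheptanoate
Product: 13 (7-methoxy-7-oxoheptyl)triphenylphosphonium bromide
Conditions: PPh3, MeCN, reflux
Reagents that add atoms: triphenylphosphine, c1ccc(cc1)P(c1ccccc1)c1ccccc1
Why: SN2 quaternisation of triphenylphosphine by an unhindered primary bromide; the ester does not interfere.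

Step 7
Reactants: 11 aldehyde; 13 phosphonium bromide
Product: 15 methyl (7Z,9S,10R)-9-[(benzyloxy)methyl]-12-[(tert-butyldimethylsilyl)oxy]-10-[(triisopropylsilyl)oxy]dodec-7-enoate, via phosphonium ylide 14 (not isolated)
Conditions: NaN(SiMe3)2, THF, −78 °C; then 11, −78 °C → rt
Reagents that add atoms: none
Why: Wittig olefination with a non-stabilised ylide under lithium-free conditions gives the Z alkene through the kinetically preferred cis-oxaphosphetane. The low temperature protects the C12 centre of the aldehyde.

Step 8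
Reactants: 15 bis-silyl ether
Product: 16 methyl (7Z,9S,10R)-9-[(benzyloxy)methyl]-12-hydroxy-10-[(triisopropylsilyl)oxy]dodec-7-enoate
Conditions: camphorsulfonic acid (cat.), MeOH/CH2Cl2, 0 °C
Reagents that add atoms: none
Why: Acid-catalysed methanolysis cleaves the unhindered primary tert-butyldimethylsilyl ether much faster than the secondary triisopropylsilyl ether; the methyl ester is degenerate in methanol.

Step 9
Reactants: 16 primary alcohol
Product: 17 methyl (7Z,9S,10R)-9-[(benzyloxy)methyl]-12-oxo-10-[(triisopropylsilyl)oxy]dodec-7-enoate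
Conditions: Dess–Martin periodinane, pyridine, CH2Cl2, 0 °C → rt
Reagents that add atoms: none
Why: Dess–Martin oxidation under neutral conditions gives the β-silyloxy aldehyde (C9) without β-elimination; it is taken on crude.

Step 10
Reactants: 17 aldehyde
Product: 18 methyl (7Z,9S,10R)-9-[(benzyloxy)methyl]-12-(hydroxyimino)-10-[(triisopropylsilyl)oxy]dodec-7-enoate
Conditions: NH2OH·HCl, NaOAc, MeOH, rt
Reagents that add atoms: hydroxylamine hydrochloride, Cl.NO
Why: Oxime formation by condensation of the aldehyde with hydroxylamine under acetate buffering, which is too mild to eliminate the β-silyloxy group.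

Step 11
Reactants: 18 aldoxime
Product: 20 methyl 6-[(3R,3aR,4S,5R)-4-[(benzyloxy)methyl]-5-[(triisopropylsilyl)oxy]-3a,4,5,6-tetrahydro-3H-cyclopenta[c]isoxazol-3-yl]hexanoate, via nitrile oxide 19 (not isolated)
Conditions: aq. NaOCl, CH2Cl2 (0.02 M), 0 °C → rt
Reagents that add atoms: none
Why: Hypochlorite oxidises the aldoxime to nitrile oxide 19, which adds as a 1,3-dipole to the tethered Z alkene in a concerted suprafacial [3+2] cycloaddition; the closest known reaction type is the intramolecular nitrile oxide–olefin cycloaddition that gives cyclopenta-fused isoxazolines. The cyclopentane closes in the 5-exo sense by bonding the dipole carbon C9 to the proximal alkene carbon C8, and the isoxazoline closes in the same event by bonding the dipole oxygen to C7; the three-atom tether (C10–C12) allows only this fused mode. C8 is controlled by C12: allylic 1,3-strain in the Z alkene holds the C12–H bond in the alkene plane, so the tether through C11 and the benzyloxymethyl group lie on opposite faces and C9 can reach C8 only anti to C13, which places the C7 arm trans to C13 with the C11 silyloxy group pseudo-equatorial. C7 is controlled by the alkene geometry, because suprafacial addition to the Z alkene puts C6 and C12 cis on the isoxazoline; this centre is erased in step 14. The step needs facial selectivity (secured by the Z geometry and the C12 centre), site selectivity (C7=C8 is the only π bond present because C13 is held as a benzyl ether) and ring closure faster than dimerisation of the dipole (secured by the five-membered closure and dilution). Ester, silyl ether and benzyl ether are inert to cold two-phase hypochlorite.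

Step 12
Reactants: 20 isoxazoline
Product: 22 methyl (7R)-7-[(1S,2S,3R)-2-[(benzyloxy)methyl]-5-oxo-3-[(triisopropylsilyl)oxy]cyclopentyl]-7-hydroxyheptanoate, via β-hydroxy imine 21 (not isolated)
Conditions: H2 (1 atm), Raney Ni, B(OH)3, MeOH/H2O 5:1, rt
Reagents that add atoms: water, O
Why: Hydrogenolysis of the isoxazoline N–O bond followed by hydrolysis of the imine unmasks the aldol-type β-hydroxy ketone. The boric acid buffer traps ammonia and suppresses retro-aldol cleavage, C8 epimerisation and loss of the C11 silyloxy group, and the benzyl ether should survive at 1 atm.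

Step 13
Reactants: 22 β-hydroxy ketone
Product: 23 methyl (7R)-7-[(1S,2S,3R)-2-[(benzyloxy)methyl]-5-oxo-3-[(triisopropylsilyl)oxy]cyclopentyl]-7-[(phenoxycarbonothioyl)oxy]heptanoate
Conditions: PhOC(S)Cl, pyridine, DMAP (cat.), CH2Cl2, 0 °C
Reagents that add atoms: O-phenyl chlorothionoformate, ClC(=S)Oc1ccccc1
Why: Thioacylation of the secondary C7 alcohol, the first half of a Barton–McCombie deoxygenation; pyridine at 0 °C is a weak enough base that E1cB loss of the new leaving group from the β-position of the ketone should stay slow.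

Step 14
Reactants: 23 thionocarbonate
Product: 24 methyl 7-[(1R,2S,3R)-2-[(benzyloxy)methyl]-5-oxo-3-[(triisopropylsilyl)oxy]cyclopentyl]heptanoate
Conditions: Bu3SnH (excess, added in one portion), AIBN (cat.), toluene, 80 °C
Reagents that add atoms: none
Why: Barton–McCombie radical deoxygenation: the stannyl radical adds to sulfur, β-scission releases the secondary C7 radical, and this is reduced by the stannane. A high stannane concentration makes hydrogen transfer faster than 1,2-acyl migration of the β-keto radical, and C8 is not touched.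

Step 15
Reactants: 24 cyclopentanone
Product: 25 methyl 7-[(1R,2S,3R,5S)-2-[(benzyloxy)methyl]-5-hydroxy-3-[(triisopropylsilyl)oxy]cyclopentyl]heptanoate
Conditions: LiBH(s-Bu)3, THF, −78 °C; then H2O
Reagents that add atoms: none
Why: Substrate-controlled reduction with a bulky trialkylborohydride: hydride enters from the β face, away from the adjacent C8 chain and the C11 silyloxy group on the α face, giving the 9α (S) alcohol. The methyl ester is inert at −78 °C.

Step 16
Reactants: 25 9α-alcohol
Product: 26 methyl 7-[(1R,2S,3R,5S)-2-[(benzyloxy)methyl]-5-[(tert-butyldimethylsilyl)oxy]-3-[(triisopropylsilyl)oxy]cyclopentyl]heptanoate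
Conditions: t-BuMe2SiOTf, 2,6-lutidine, CH2Cl2, −78 → 0 °C
Reagents that add atoms: tert-butyldimethylsilyl trifluoromethanesulfonate, CC(C)(C)[Si](C)(C)OS(=O)(=O)C(F)(F)F
Why: Silyl triflate silylation of the hindered secondary O9, so that debenzylation, oxidation, olefination and C15 reduction meet no free ring hydroxyl.

Step 17
Reactants: 26 benzyl ether
Product: 27 methyl 7-[(1R,2S,3R,5S)-5-[(tert-butyldimethylsilyl)oxy]-2-(hydroxymethyl)-3-[(triisopropylsilyl)oxy]cyclopentyl]heptanoate
Conditions: H2 (1 atm), Pd(OH)2/C, EtOAc, rt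
Reagents that add atoms: none
Why: Catalytic hydrogenolysis of the benzyl ether at a stage where the molecule contains no alkene; silyl ethers and the ester are stable in ethyl acetate.

Step 18
Reactants: 27 primary alcohol
Product: 28 methyl 7-[(1R,2R,3R,5S)-5-[(tert-butyldimethylsilyl)oxy]-2-formyl-3-[(triisopropylsilyl)oxy]cyclopentyl]heptanoate
Conditions: Dess–Martin periodinane, pyridine, CH2Cl2, 0 °C → rt
Reagents that add atoms: none
Why: Dess–Martin oxidation gives the C13 aldehyde under neutral conditions that leave the C12 centre and the β-silyloxy group at C11 intact; the aldehyde is used directly.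

Step 19
Reactants: 28 aldehyde; 29 dimethyl (2-oxoheptyl)phosphonate
Product: 31 methyl 7-[(1R,2R,3R,5S)-5-[(tert-butyldimethylsilyl)oxy]-2-[(1E)-3-oxooct-1-en-1-yl]-3-[(triisopropylsilyl)oxy]cyclopentyl]heptanoate, via lithiated phosphonate 30 (not isolated)
Conditions: LiCl, i-Pr2NEt, MeCN, rt
Reagents that add atoms: none
Why: Horner–Wadsworth–Emmons olefination under Masamune–Roush conditions: reversible addition of the stabilised phosphonate anion leads to the E enone, and the weak amine base spares the epimerisable aldehyde.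

Step 20
Reactants: 31 enone
Product: 32 methyl 7-[(1R,2R,3R,5S)-5-[(tert-butyldimethylsilyl)oxy]-2-[(1E,3S)-3-hydroxyoct-1-en-1-yl]-3-[(triisopropylsilyl)oxy]cyclopentyl]heptanoate
Conditions: (R)-2-methyl-CBS-oxazaborolidine (20 mol %), catecholborane, toluene, −78 °C
Reagents that add atoms: none
Why: CBS reduction: the (R)-oxazaborolidine binds the ketone with the alkenyl group as the large substituent and delivers hydride to the face that gives the 15S alcohol. This is reagent control, as the ring centres are too remote to bias C15, and 1,2-reduction is favoured at low temperature.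

Step 21
Reactants: 32 bis-silyl ether
Product: 33 prostaglandin F1α methyl ester, methyl 7-[(1R,2R,3R,5S)-3,5-dihydroxy-2-[(1E,3S)-3-hydroxyoct-1-en-1-yl]cyclopentyl]heptanoate
Conditions: HF·pyridine, pyridine, THF, 0 °C → rt
Reagents that add atoms: none
Why: Fluoride-driven cleavage of both silyl ethers; the pyridine-buffered reagent spares the allylic C15 alcohol and the ester.

Step 22
Reactants: 33 methyl ester
Product: 34 prostaglandin F1α, 7-[(1R,2R,3R,5S)-3,5-dihydroxy-2-[(1E,3S)-3-hydroxyoct-1-en-1-yl]cyclopentyl]heptanoic acid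
Conditions: LiOH, THF/H2O, rt; then dilute HCl to pH 4, 0 °C
Reagents that add atoms: lithium hydroxide, [Li+].[OH-]
Why: Saponification of the methyl ester; the triol has no β-hydroxy ketone and tolerates aqueous base, and brief cold acidification liberates the acid.

## Compound list

1 | 3-(benzyloxy)propanoic acid | OC(=O)CCOCc1ccccc1 | starting material
2 | (S)-4-benzyl-1,3-oxazolidin-2-one | O=C1N[C@@H](Cc2ccccc2)CO1 | starting material
3 | 3-(benzyloxy)propanoic pivalic anhydride | CC(C)(C)C(=O)OC(=O)CCOCc1ccccc1 | intermediate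
4 | (S)-4-benzyl-3-[3-(benzyloxy)propanoyl]-1,3-oxazolidin-2-one | O=C(CCOCc1ccccc1)N1[C@@H](Cc2ccccc2)COC1=O | intermediate
5 | 3-[(tert-butyldimethylsilyl)oxy]propanal | O=CCCO[Si](C)(C)C(C)(C)C | starting material
6 | (Z)-dibutylboron enolate of 4 | CCCCB(CCCC)O/C(=C\COCc1ccccc1)N1[C@@H](Cc2ccccc2)COC1=O | intermediate
7 | O-dibutylboryl aldolate of 8 | CCCCB(CCCC)O[C@H](CCO[Si](C)(C)C(C)(C)C)[C@H](COCc1ccccc1)C(=O)N1[C@@H](Cc2ccccc2)COC1=O | intermediate
8 | (S)-4-benzyl-3-[(2S,3R)-2-[(benzyloxy)methyl]-5-[(tert-butyldimethylsilyl)oxy]-3-hydroxypentanoyl]-1,3-oxazolidin-2-one | CC(C)(C)[Si](C)(C)OCC[C@@H](O)[C@H](COCc1ccccc1)C(=O)N1[C@@H](Cc2ccccc2)COC1=O | intermediate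
9 | (S)-4-benzyl-3-[(2S,3R)-2-[(benzyloxy)methyl]-5-[(tert-butyldimethylsilyl)oxy]-3-[(triisopropylsilyl)oxy]pentanoyl]-1,3-oxazolidin-2-one | CC(C)(C)[Si](C)(C)OCC[C@@H](O[Si](C(C)C)(C(C)C)C(C)C)[C@H](COCc1ccccc1)C(=O)N1[C@@H](Cc2ccccc2)COC1=O | intermediate
10 | (2S,3R)-2-[(benzyloxy)methyl]-5-[(tert-butyldimethylsilyl)oxy]-3-[(triisopropylsilyl)oxy]pentan-1-ol | CC(C)(C)[Si](C)(C)OCC[C@@H](O[Si](C(C)C)(C(C)C)C(C)C)[C@H](COCc1ccccc1)CO | intermediate
11 | (2S,3R)-2-[(benzyloxy)methyl]-5-[(tert-butyldimethylsilyl)oxy]-3-[(triisopropylsilyl)oxy]pentanal | CC(C)(C)[Si](C)(C)OCC[C@@H](O[Si](C(C)C)(C(C)C)C(C)C)[C@H](COCc1ccccc1)C=O | intermediate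
12 | methyl 7-bromoheptanoate | COC(=O)CCCCCCBr | starting material
13 | (7-methoxy-7-oxoheptyl)triphenylphosphonium bromide | COC(=O)CCCCCC[P+](c1ccccc1)(c1ccccc1)c1ccccc1.[Br-] | intermediate
14 | methyl 7-(triphenylphosphoranylidene)heptanoate | COC(=O)CCCCCC=P(c1ccccc1)(c1ccccc1)c1ccccc1 | intermediate
15 | methyl (7Z,9S,10R)-9-[(benzyloxy)methyl]-12-[(tert-butyldimethylsilyl)oxy]-10-[(triisopropylsilyl)oxy]dodec-7-enoate | CC(C)(C)[Si](C)(C)OCC[C@@H](O[Si](C(C)C)(C(C)C)C(C)C)[C@H](COCc1ccccc1)/C=C\CCCCCC(=O)OC | intermediate
16 | methyl (7Z,9S,10R)-9-[(benzyloxy)methyl]-12-hydroxy-10-[(triisopropylsilyl)oxy]dodec-7-enoate | OCC[C@@H](O[Si](C(C)C)(C(C)C)C(C)C)[C@H](COCc1ccccc1)/C=C\CCCCCC(=O)OC | intermediate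
17 | methyl (7Z,9S,10R)-9-[(benzyloxy)methyl]-12-oxo-10-[(triisopropylsilyl)oxy]dodec-7-enoate | O=CC[C@@H](O[Si](C(C)C)(C(C)C)C(C)C)[C@H](COCc1ccccc1)/C=C\CCCCCC(=O)OC | intermediate
18 | methyl (7Z,9S,10R)-9-[(benzyloxy)methyl]-12-(hydroxyimino)-10-[(triisopropylsilyl)oxy]dodec-7-enoate | ON=CC[C@@H](O[Si](C(C)C)(C(C)C)C(C)C)[C@H](COCc1ccccc1)/C=C\CCCCCC(=O)OC | intermediate
19 | methyl (7Z,9S,10R)-9-[(benzyloxy)methyl]-11-cyano-10-[(triisopropylsilyl)oxy]undec-7-enoate N-oxide (nitrile oxide at C9) | [O-][N+]#CC[C@@H](O[Si](C(C)C)(C(C)C)C(C)C)[C@H](COCc1ccccc1)/C=C\CCCCCC(=O)OC | intermediate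
20 | methyl 6-[(3R,3aR,4S,5R)-4-[(benzyloxy)methyl]-5-[(triisopropylsilyl)oxy]-3a,4,5,6-tetrahydro-3H-cyclopenta[c]isoxazol-3-yl]hexanoate | COC(=O)CCCCC[C@H]1ON=C2C[C@@H](O[Si](C(C)C)(C(C)C)C(C)C)[C@H](COCc3ccccc3)[C@@H]12 | intermediate
21 | methyl (7R)-7-[(1R,2S,3R)-2-[(benzyloxy)methyl]-5-imino-3-[(triisopropylsilyl)oxy]cyclopentyl]-7-hydroxyheptanoate | COC(=O)CCCCC[C@@H](O)[C@H]1C(=N)C[C@@H](O[Si](C(C)C)(C(C)C)C(C)C)[C@@H]1COCc1ccccc1 | intermediate
22 | methyl (7R)-7-[(1S,2S,3R)-2-[(benzyloxy)methyl]-5-oxo-3-[(triisopropylsilyl)oxy]cyclopentyl]-7-hydroxyheptanoate | COC(=O)CCCCC[C@@H](O)[C@H]1C(=O)C[C@@H](O[Si](C(C)C)(C(C)C)C(C)C)[C@@H]1COCc1ccccc1 | intermediate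
23 | methyl (7R)-7-[(1S,2S,3R)-2-[(benzyloxy)methyl]-5-oxo-3-[(triisopropylsilyl)oxy]cyclopentyl]-7-[(phenoxycarbonothioyl)oxy]heptanoate | COC(=O)CCCCC[C@@H](OC(=S)Oc1ccccc1)[C@H]1C(=O)C[C@@H](O[Si](C(C)C)(C(C)C)C(C)C)[C@@H]1COCc1ccccc1 | intermediate
24 | methyl 7-[(1R,2S,3R)-2-[(benzyloxy)methyl]-5-oxo-3-[(triisopropylsilyl)oxy]cyclopentyl]heptanoate | COC(=O)CCCCCC[C@H]1C(=O)C[C@@H](O[Si](C(C)C)(C(C)C)C(C)C)[C@@H]1COCc1ccccc1 | intermediate
25 | methyl 7-[(1R,2S,3R,5S)-2-[(benzyloxy)methyl]-5-hydroxy-3-[(triisopropylsilyl)oxy]cyclopentyl]heptanoate | COC(=O)CCCCCC[C@H]1[C@@H](O)C[C@@H](O[Si](C(C)C)(C(C)C)C(C)C)[C@@H]1COCc1ccccc1 | intermediate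
26 | methyl 7-[(1R,2S,3R,5S)-2-[(benzyloxy)methyl]-5-[(tert-butyldimethylsilyl)oxy]-3-[(triisopropylsilyl)oxy]cyclopentyl]heptanoate | COC(=O)CCCCCC[C@H]1[C@@H](O[Si](C)(C)C(C)(C)C)C[C@@H](O[Si](C(C)C)(C(C)C)C(C)C)[C@@H]1COCc1ccccc1 | intermediate
27 | methyl 7-[(1R,2S,3R,5S)-5-[(tert-butyldimethylsilyl)oxy]-2-(hydroxymethyl)-3-[(triisopropylsilyl)oxy]cyclopentyl]heptanoate | COC(=O)CCCCCC[C@H]1[C@@H](O[Si](C)(C)C(C)(C)C)C[C@@H](O[Si](C(C)C)(C(C)C)C(C)C)[C@@H]1CO | intermediate
28 | methyl 7-[(1R,2R,3R,5S)-5-[(tert-butyldimethylsilyl)oxy]-2-formyl-3-[(triisopropylsilyl)oxy]cyclopentyl]heptanoate | COC(=O)CCCCCC[C@H]1[C@@H](O[Si](C)(C)C(C)(C)C)C[C@@H](O[Si](C(C)C)(C(C)C)C(C)C)[C@@H]1C=O | intermediate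
29 | dimethyl (2-oxoheptyl)phosphonate | CCCCCC(=O)CP(=O)(OC)OC | starting material
30 | lithium salt of the carbanion of dimethyl (2-oxoheptyl)phosphonate | CCCCCC(=O)[CH-]P(=O)(OC)OC.[Li+] | intermediate
31 | methyl 7-[(1R,2R,3R,5S)-5-[(tert-butyldimethylsilyl)oxy]-2-[(1E)-3-oxooct-1-en-1-yl]-3-[(triisopropylsilyl)oxy]cyclopentyl]heptanoate | CCCCCC(=O)/C=C/[C@@H]1[C@@H](CCCCCCC(=O)OC)[C@@H](O[Si](C)(C)C(C)(C)C)C[C@H]1O[Si](C(C)C)(C(C)C)C(C)C | intermediate
32 | methyl 7-[(1R,2R,3R,5S)-5-[(tert-butyldimethylsilyl)oxy]-2-[(1E,3S)-3-hydroxyoct-1-en-1-yl]-3-[(triisopropylsilyl)oxy]cyclopentyl]heptanoate | CCCCC[C@H](O)/C=C/[C@@H]1[C@@H](CCCCCCC(=O)OC)[C@@H](O[Si](C)(C)C(C)(C)C)C[C@H]1O[Si](C(C)C)(C(C)C)C(C)C | intermediate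
33 | prostaglandin F1α methyl ester, methyl 7-[(1R,2R,3R,5S)-3,5-dihydroxy-2-[(1E,3S)-3-hydroxyoct-1-en-1-yl]cyclopentyl]heptanoate | CCCCC[C@H](O)/C=C/[C@@H]1[C@@H](CCCCCCC(=O)OC)[C@@H](O)C[C@H]1O | intermediate
34 | prostaglandin F1α, 7-[(1R,2R,3R,5S)-3,5-dihydroxy-2-[(1E,3S)-3-hydroxyoct-1-en-1-yl]cyclopentyl]heptanoic acid | CCCCC[C@H](O)/C=C/[C@@H]1[C@@H](CCCCCCC(=O)O)[C@@H](O)C[C@H]1O | target

## Step count and least certain steps

Total: 22 steps. Longest linear sequence: 21 steps (steps 1–5 and 7–22 from 1; step 6 is a one-step side branch).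

**Step 11 (key step).** Two processes are most likely to go wrong. Facial selectivity at C8 can erode if the rotamer with C13 in the alkene plane takes part, because the allylic-strain difference is finite. The dipole can also dimerise or suffer further attack by hypochlorite if ring closure is slow.

The fallback replaces the nitrile oxide by a silyl nitronate, a less reactive and more selective dipole. It sets out from 16.
- Iodination (I2, PPh3, imidazole) gives methyl (7Z,9S,10R)-9-[(benzyloxy)methyl]-12-iodo-10-[(triisopropylsilyl)oxy]dodec-7-enoate F1.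
- Displacement with NaNO2 in DMF gives the 12-nitro analogue F2.
- Me3SiCl and Et3N convert F2 into its trimethylsilyl nitronate F3, which cyclises onto the Z alkene to the cis-fused N-(trimethylsilyloxy)isoxazolidine F4.
- Acid-induced loss of silanol (TsOH) returns the route at 20.

**Step 13 (with step 14, which depends on it).** During thioacylation, base-induced E1cB loss of the thionocarbonate from the β-position of the ketone is the main danger. In the radical step, a 1,2-acyl migration of the β-keto radical (ring expansion) can compete with hydrogen transfer.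

The fallback accepts the elimination and restores C8 under thermodynamic control. It sets out from 22.
- MsCl and Et3N give the C7 methanesulfonate of 22 F5.
- DBU eliminates F5 to methyl (7E)-7-[(2S,3R)-2-[(benzyloxy)methyl]-5-oxo-3-[(triisopropylsilyl)oxy]cyclopentylidene]heptanoate F6.
- Conjugate reduction with [(Ph3P)CuH]6, protonation, and KOAc-mediated equilibration of C8 in MeOH to the more stable trans arrangement return the route at 24.

**Step 2.** The enolate may expel benzyloxide (β-elimination to the acryloyl imide), or enolisation may be incomplete, since the acyl group has a leaving group β to the carbonyl.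

The fallback builds the C11/C12 pair by epoxide opening instead. It sets out from 5 and returns at 11.
- Wittig reaction with Ph3P=CHCO2Et gives ethyl (2E)-5-[(tert-butyldimethylsilyl)oxy]pent-2-enoate F7.
- Reduction with i-Bu2AlH gives (2E)-5-[(tert-butyldimethylsilyl)oxy]pent-2-en-1-ol F8.
- Sharpless epoxidation (Ti(O-i-Pr)4, D-(−)-diethyl tartrate, t-BuOOH) gives [(2R,3R)-3-{2-[(tert-butyldimethylsilyl)oxy]ethyl}oxiran-2-yl]methanol F9.
- CH2=CHMgBr with CuI opens F9 at C12 with inversion to (2S,3R)-5-[(tert-butyldimethylsilyl)oxy]-2-ethenylpentane-1,3-diol F10.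
- Primary benzylation (Bu2SnO; BnBr, CsF) gives (3R,4S)-4-[(benzyloxy)methyl]-1-[(tert-butyldimethylsilyl)oxy]hex-5-en-3-ol F11.
- Silylation with i-Pr3SiOTf gives (3R,4S)-4-[(benzyloxy)methyl]-1-[(tert-butyldimethylsilyl)oxy]-3-[(triisopropylsilyl)oxy]hex-5-ene F12.
- Ozonolysis (O3; PPh3) gives 11.

**Step 7.** Z selectivity may erode, C12 may epimerise, or silanol may be lost from the α-branched β-silyloxy aldehyde under the basic ylide.

The fallback reverses the polarity of the olefination so that no such aldehyde is needed. It sets out from 10 and returns at 15.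
- I2, PPh3 and imidazole give (2S,3R)-2-[(benzyloxy)methyl]-5-[(tert-butyldimethylsilyl)oxy]-1-iodo-3-[(triisopropylsilyl)oxy]pentane F13.
- Heating with PPh3 gives [(2S,3R)-2-[(benzyloxy)methyl]-5-[(tert-butyldimethylsilyl)oxy]-3-[(triisopropylsilyl)oxy]pentyl]triphenylphosphonium iodide F14.
- NaN(SiMe3)2 gives the corresponding ylide F15, which reacts with commercial methyl 7-oxoheptanoate at −78 °C to give 15.

**Step 20.** Facial selectivity at C15 may be incomplete if the bulky silyloxy group at C11 opposes the catalyst, and some conjugate reduction may occur.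

The fallback brings C15 in preformed. It sets out from 28 and returns at 32.
- Methylenation (Ph3P=CH2 from Ph3PCH3Br and KO-t-Bu) gives methyl 7-[(1R,2R,3R,5S)-5-[(tert-butyldimethylsilyl)oxy]-2-ethenyl-3-[(triisopropylsilyl)oxy]cyclopentyl]heptanoate F16.
- E-selective cross-metathesis with (S)-oct-1-en-3-ol, using the second-generation Hoveyda–Grubbs catalyst (H2IMes)Cl2Ru=CH(2-i-PrO-C6H4), gives 32 directly.

## Further compounds

F1 | step 11 | methyl (7Z,9S,10R)-9-[(benzyloxy)methyl]-12-iodo-10-[(triisopropylsilyl)oxy]dodec-7-enoate | ICC[C@@H](O[Si](C(C)C)(C(C)C)C(C)C)[C@H](COCc1ccccc1)/C=C\CCCCCC(=O)OC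
F2 | step 11 | methyl (7Z,9S,10R)-9-[(benzyloxy)methyl]-12-nitro-10-[(triisopropylsilyl)oxy]dodec-7-enoate | [O-][N+](=O)CC[C@@H](O[Si](C(C)C)(C(C)C)C(C)C)[C@H](COCc1ccccc1)/C=C\CCCCCC(=O)OC
F3 | step 11 | trimethylsilyl nitronate of F2 | C[Si](C)(C)O[N+]([O-])=CC[C@@H](O[Si](C(C)C)(C(C)C)C(C)C)[C@H](COCc1ccccc1)/C=C\CCCCCC(=O)OC
F4 | step 11 | methyl 6-[(3R,3aR,4S,5R,6aS)-4-[(benzyloxy)methyl]-5-[(triisopropylsilyl)oxy]-1-[(trimethylsilyl)oxy]hexahydro-1H-cyclopenta[c]isoxazol-3-yl]hexanoate | COC(=O)CCCCC[C@H]1ON(O[Si](C)(C)C)[C@H]2C[C@@H](O[Si](C(C)C)(C(C)C)C(C)C)[C@H](COCc3ccccc3)[C@@H]12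
F5 | step 13 | methyl (7R)-7-[(1S,2S,3R)-2-[(benzyloxy)methyl]-5-oxo-3-[(triisopropylsilyl)oxy]cyclopentyl]-7-[(methylsulfonyl)oxy]heptanoate | COC(=O)CCCCC[C@@H](OS(C)(=O)=O)[C@H]1C(=O)C[C@@H](O[Si](C(C)C)(C(C)C)C(C)C)[C@@H]1COCc1ccccc1
F6 | step 13 | methyl (7E)-7-[(2S,3R)-2-[(benzyloxy)methyl]-5-oxo-3-[(triisopropylsilyl)oxy]cyclopentylidene]heptanoate | COC(=O)CCCCC/C=C1/C(=O)C[C@@H](O[Si](C(C)C)(C(C)C)C(C)C)[C@@H]1COCc1ccccc1
F7 | step 2 | ethyl (2E)-5-[(tert-butyldimethylsilyl)oxy]pent-2-enoate | CCOC(=O)/C=C/CCO[Si](C)(C)C(C)(C)C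
F8 | step 2 | (2E)-5-[(tert-butyldimethylsilyl)oxy]pent-2-en-1-ol | OC/C=C/CCO[Si](C)(C)C(C)(C)C
F9 | step 2 | [(2R,3R)-3-{2-[(tert-butyldimethylsilyl)oxy]ethyl}oxiran-2-yl]methanol | OC[C@H]1O[C@@H]1CCO[Si](C)(C)C(C)(C)C
F10 | step 2 | (2S,3R)-5-[(tert-butyldimethylsilyl)oxy]-2-ethenylpentane-1,3-diol | CC(C)(C)[Si](C)(C)OCC[C@@H](O)[C@H](CO)C=C
F11 | step 2 | (3R,4S)-4-[(benzyloxy)methyl]-1-[(tert-butyldimethylsilyl)oxy]hex-5-en-3-ol | CC(C)(C)[Si](C)(C)OCC[C@@H](O)[C@H](COCc1ccccc1)C=C
F12 | step 2 | (3R,4S)-4-[(benzyloxy)methyl]-1-[(tert-butyldimethylsilyl)oxy]-3-[(triisopropylsilyl)oxy]hex-5-ene | CC(C)(C)[Si](C)(C)OCC[C@@H](O[Si](C(C)C)(C(C)C)C(C)C)[C@H](COCc1ccccc1)C=C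
F13 | step 7 | (2S,3R)-2-[(benzyloxy)methyl]-5-[(tert-butyldimethylsilyl)oxy]-1-iodo-3-[(triisopropylsilyl)oxy]pentane | CC(C)(C)[Si](C)(C)OCC[C@@H](O[Si](C(C)C)(C(C)C)C(C)C)[C@H](COCc1ccccc1)CI
F14 | step 7 | [(2S,3R)-2-[(benzyloxy)methyl]-5-[(tert-butyldimethylsilyl)oxy]-3-[(triisopropylsilyl)oxy]pentyl]triphenylphosphonium iodide | CC(C)(C)[Si](C)(C)OCC[C@@H](O[Si](C(C)C)(C(C)C)C(C)C)[C@H](COCc1ccccc1)C[P+](c1ccccc1)(c1ccccc1)c1ccccc1.[I-]
F15 | step 7 | ylide of F14, [(2S,3R)-2-[(benzyloxy)methyl]-5-[(tert-butyldimethylsilyl)oxy]-3-[(triisopropylsilyl)oxy]pentylidene]triphenylphosphorane | CC(C)(C)[Si](C)(C)OCC[C@@H](O[Si](C(C)C)(C(C)C)C(C)C)[C@H](COCc1ccccc1)C=P(c1ccccc1)(c1ccccc1)c1ccccc1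
F16 | step 20 | methyl 7-[(1R,2R,3R,5S)-5-[(tert-butyldimethylsilyl)oxy]-2-ethenyl-3-[(triisopropylsilyl)oxy]cyclopentyl]heptanoate | C=C[C@@H]1[C@@H](CCCCCCC(=O)OC)[C@@H](O[Si](C)(C)C(C)(C)C)C[C@H]1O[Si](C(C)C)(C(C)C)C(C)C
A1 | alternative 1 | 11,15-bisformate of the bicyclic γ-lactone carrying the complete ω chain | CCCCC[C@H](OC=O)/C=C/[C@@H]1[C@H]2CC(=O)O[C@H]2C[C@H]1OC=O
A2 | alternative 1 | bicyclo[3.1.0]hexane-fused γ-lactone with C13 bridging C11 and C12 on the β face and the C14,C15 diol as a 2-methoxy-1,3-dioxolane | CCCCC[C@@H]1OC(OC)O[C@@H]1[C@@H]1[C@H]2C[C@@H]3OC(=O)C[C@@H]3[C@@H]12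
A3 | alternative 2 | C13 aldehyde of the bicyclic lactol methyl ether with O11 benzoate | O=C[C@@H]1[C@H]2CC(OC)O[C@H]2C[C@H]1OC(=O)c1ccccc1
A4 | alternative 2 | cyclohexane amino alcohol (C12 amine, C13 carbinol, O11 benzoate) fused to the lactol methyl ether | N[C@@H]1[C@@H](O)[C@H]2CC(OC)O[C@H]2C[C@H]1OC(=O)c1ccccc1
A5 | alternative 2 | phloroglucinol | Oc1cc(O)cc(O)c1
A6 | alternative 3 | (3aR,6aS)-2-hydroxy-3,3a,6,6a-tetrahydro-2H-cyclopenta[b]furan-5-carbaldehyde | O=CC1=C[C@H]2CC(O)O[C@H]2C1
A7 | alternative 3 | succinaldehyde | O=CCCC=O
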